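**Numbering used throughout.** Ring: C1 (bears the chain), C2, C3, C4 (bears the methyl), C5, C6. Chain: C7 (=C14H2), C8, C9, C10, C11. Stereodescriptors quoted with these locants refer to this numbering.

## The problem

- The target 21 is a bisabolane in which every ring carbon is substituted: C1 carries the chain, C2 a tiglate, C3/C4 an epoxide with the C4 methyl, C5 the ketone and C6 an acetate. The chain holds an exocyclic methylene on C7, a second tiglate at the allylic carbon C8 and a trisubstituted epoxide at C10/C11.
- No rings have to be fused; the task is to place seven oxygen-bearing carbons and seven stereocentres (C1, C2, C3, C4, C6, C8, C10) on fifteen skeletal carbons.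
- On the ring, the chain, the C2 ester and the epoxide oxygen share one face and the C6 acetate lies on the other. C1 can therefore set C6 directly and C2–C4 by relay. C8 and C10 are insulated from the ring by the sp2 carbon C7 and from each other by C9, and need reagent control.
- Several groups are fragile: the α,β-epoxy ketone, the α-acetoxy ketone (epimerisable C6, base-labile acetate), the acid-labile 2,2-dimethyloxirane (which a free C8 hydroxyl can open), and the allylic C8 ester (ionisable by zerovalent palladium). γ-Oxygenated cyclohexenone intermediates can also lose water to phenols.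
- The enabling feature: once the ring epoxide is read as an epoxidised enone, C2–O and C5=O stand 1,4 across C3=C4(CH3). That is the pattern left when dioxygen adds across the termini of a cyclohexa-1,3-diene and the peroxide is opened by base.
- The diene concerned (C2=C3–C4(CH3)=C5, chain on C1) has the p-menthane pattern and lies two steps from a carvone-type enone. The carbocycle, the C4 methyl, C1 and C7/C8/C14 can therefore be bought.
- The catch is that oxygen will arrive anti to the chain whereas the C2 ester must end syn. The plan uses this: the trans C2 oxygen first steers the epoxidation and is inverted last.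

## Retrosynthesis

**C2–O (acyl) bond, 21 ⇒ 20 + 13.** The C2 ester is made last, with inversion, from the trans epoxy alcohol 20 and tiglic acid 13. This lets the trans C2 oxygen be used earlier as a directing group. The forward reaction must be an SN2 displacement on the face that already holds the chain and the epoxide.

**C3–O and C4–O, 20 ⇒ 19 ⇒ 18.** The ring epoxide is removed to the enone 18; silyl ether 19 is the direct epoxidation product. Nucleophilic epoxidation is the only mode an enone accepts. It must deliver oxygen anti to the bulky C2 silyl ether, which places the epoxide on the chain face. Epoxidising before the C6 acetate is present was considered; it would replace a one-step acetoxylation by a strong-base enolate oxidation of an epoxy ketone.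

**C6–O, 18 ⇒ 17 ⇒ 16.** The acetate is cut back to the α′-methylene of enone 17, the silyl ether of 16. Direct α′-acetoxylation of an enone does this in one step, and the adjacent C1 chain should send the acetate trans. The only demand is survival of the side-chain epoxide.

**C2–O and C5–O (key), 16 ⇒ 15 ⇒ 14.** Both ring oxygens of 16 come from one molecule of dioxygen, added across C2 and C5 of diene 14 to give endoperoxide 15, which base opens to the hydroxy enone. Stepwise γ-oxidation of a preformed C5 enone would be the neighbouring cut, but that approach has no control of the C2 configuration. Here the C1 chain sets it. The precursor loses two oxygens and one stereocentre. The forward step needs anti addition, cycloaddition over ene reaction, and proton removal at C5.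

**C8 ester and the diene, 14 ⇒ 12 + 13; 12 ⇒ 11 ⇒ 10 ⇒ 9 ⇒ 8.**
- The tiglate is put on alcohol 12 after the diene exists.
- Diene 11 comes from dienyl triflate 10 by palladium-catalysed reduction.
- Triflate 10 comes from the kinetic dienolate 9 of enone 8.
- C8 is kept as a silyl ether through these steps. An allylic carboxylate would be exposed to zerovalent palladium and formate, and an ester would sit within reach of the enolate.
- The cost is two protecting-group steps, accepted for safety.

**C10/C11 epoxide and C10=C11, 8 ⇒ 7 ⇒ 6.** The side-chain epoxide is made from the prenyl alkene of 7 by a chiral dioxirane, while the ring is still an electron-poor enone and cannot compete. The prenyl group comes from the terminal alkene of 6 by cross-metathesis. Introducing the epoxide after the diene is formed would not be chemoselective.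

**C8–C9, 6 ⇒ 5 ⇒ 4 ⇒ 3.** The C8 carbinol and the C8–C9 bond come from allylboration of enal 3 (through borinate 4), under control of the boron ligands. A C7–C8 disconnection (ring alkenyl metal plus a chiral epoxy aldehyde) was the neighbour. It would leave C8 to substrate control and require a ring alkenyl halide that is not at hand.

**C8 oxidation level, 3 ⇒ 2 ⇒ 1.** Enal 3 is (S)-carvone 1 oxidised at the isopropenyl methyl, reached through allylic chloride 2. Compound 1 supplies C1 in the right absolute configuration, the C4 methyl and the enone needed for 10. Assembling the same ring from an unsubstituted one would cost at least three more steps and an asymmetric catalyst.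

## Roads not taken

**Alternative 1: Diels–Alder construction of the ring.**
- Cut and key step: C1–C2 and C5–C6. (1E,3E)-1,4-Bis(silyloxy)-2-methylbutadiene A1 and (E)-4-acetoxybut-3-en-2-one A2 would combine under a chiral cationic oxazaborolidine Lewis acid to give adduct A3.
- Merits: ring and four stereocentres in one catalytic step. In A3 the C2 oxygen is already cis to the C1 carbon substituent and the C6 acetate trans, exactly as in 21. No inversion at C2 and no separate acetoxylation are needed. Here it is better than the plan adopted.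
- Weak points:
  - A3 carries only an acetyl group at C1. C14, C8–C11 and the stereocentres C8 and C10 must all be grown from a methyl ketone flanked by two β-oxygen substituents, where enolisation invites β-elimination and C1 epimerisation.
  - Regiocontrol rests on the small bias of one methyl group in a diene whose two termini are otherwise equally activated.
  - C5 must later be unmasked and oxidised.
- Comparison: the adopted plan offers a purchased ring in which C1, C7, C8 and C14 are already joined, and a chain finished by reagent-controlled steps before any sensitive ring oxygen exists.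

**Alternative 2: carbene-catalysed benzoin closure at C4–C5.**
- Cut and key step: the acyclic keto aldehyde A4 would be closed by a chiral triazolium-derived carbene (acyl anion equivalent at C5 adding to the C4 methyl ketone) to give the tertiary α-hydroxy ketone A5.
- Merits: the C5 ketone and the C4 tertiary C–O bond form together under near-neutral conditions. The C4 hydroxyl trans to the C3 oxygen allows epoxide closure by SN2 at C3, so the epoxide configuration follows unambiguously. This is more certain than the face-selective epoxidation of 18.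
- Weak points:
  - A4 must already contain C1, C2, C3, C6, C8 and C10 as stereocentres, all set by acyclic methods, with three kinds of protecting group.
  - Its α-alkoxy aldehyde centre is epimerisable under the basic carbene conditions.
  - After A5, several protecting-group exchanges remain before the esters are in place.
- Comparison: the adopted plan accepts one selectivity risk in exchange for a route roughly half as long to the same oxidation pattern.

**Alternative 3: Ferrier carbocyclization of a sugar.**
- Cut and key step: C3–C4. The manno-configured 3-C-alkenyl hex-5-enopyranoside A6 would be converted by catalytic Hg(OCOCF3)2 (divalent mercury) in aqueous acetone into the β-hydroxy cyclohexanone A7.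
- Merits: a dependable ring closure. The pyranoside supplies C1, C2 and C6 with the correct relative configuration (C2 oxygen cis, C6 oxygen trans to the branch), again without inversion at C2.
- Weak points:
  - The C-branch at the sugar's C3 needs a multistep, stereocontrolled C–C bond formation.
  - The electron-rich prenyl alkene of A6 competes for the mercury salt.
  - A7 lacks both the C4 methyl and the C3=C4 unsaturation. Dehydration, α-methylation of the enone and epoxidation would follow, and the epoxidation would face the same facial question as in the adopted plan.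
- Comparison: better at C2 and C6, worse in carbon count and step economy. The adopted plan starts with the methyl-bearing enone in hand.

Key step: step 11

**Assumption:** (S)-(+)-carvone is used because its stereocentre maps onto C1 of the target with the required sense; both enantiomers are articles of commerce.

## Route

Step 1
Reactants: 1 (S)-(+)-carvone, (5S)-2-methyl-5-(prop-1-en-2-yl)cyclohex-2-en-1-one
Product: 2 (5S)-5-(3-chloroprop-1-en-2-yl)-2-methylcyclohex-2-en-1-one
Conditions: Ca(OCl)2, CO2 (dry ice), CH2Cl2/H2O, 0 °C to rt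
Reagents that add atoms: calcium hypochlorite, [Ca+2].[O-]Cl.[O-]Cl
Why: HOCl released from Ca(OCl)2 and carbonic acid chlorinates the electron-rich 1,1-disubstituted alkene in an ene-type allylic chlorination (chlorine to the terminal carbon, proton lost from the methyl group); the electron-poor enone alkene does not compete and the stereocentre is not touched.

Step 2
Reactants: 2 (5S)-5-(3-chloroprop-1-en-2-yl)-2-methylcyclohex-2-en-1-one
Product: 3 2-[(1S)-4-methyl-5-oxocyclohex-3-en-1-yl]prop-2-enal
Conditions: N-methylmorpholine N-oxide, KI (cat.), NaHCO3, 4 Å molecular sieves, MeCN, rt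
Reagents that add atoms: N-methylmorpholine N-oxide, C[N+]1([O-])CCOCC1
Why: Amine N-oxide oxidation of an activated halide (Kornblum-type): iodide-assisted SN2 attack of the N-oxide oxygen on the allylic chloride gives an alkoxyammonium salt, which loses N-methylmorpholine by elimination to leave the 2-substituted acrolein. No stereocentre is formed.

Step 3
Reactants: 3 2-[(1S)-4-methyl-5-oxocyclohex-3-en-1-yl]prop-2-enal
Product: 5 (5S)-5-[(3S)-3-hydroxyhexa-1,5-dien-2-yl]-2-methylcyclohex-2-en-1-one, via diisopinocampheylborinate ester 4 (not isolated)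
Conditions: (−)-Ipc2BOMe, allylMgBr, Et2O, 0 °C to rt; then 3, −78 °C; then HOCH2CH2NH2, rt
Reagents that add atoms: allylmagnesium bromide, C=CC[Mg]Br, whose allyl group is passed on through (−)-B-allyldiisopinocampheylborane, C=CCB([C@@H]1C[C@@H]2C[C@H]([C@H]1C)C2(C)C)[C@@H]1C[C@@H]2C[C@H]([C@H]1C)C2(C)C
Why: Brown allylboration through a closed chair transition state; the isopinocampheyl groups derived from (+)-α-pinene select the aldehyde face that gives the (S)-carbinol at C8, by analogy with aldehydes whose substituent outranks the allyl group, and the remote C1 centre should not interfere. The aldehyde reacts far faster than the enone carbonyl, and the amine work-up avoids alkaline peroxide, which would epoxidise the enone.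

Step 4
Reactants: 5 (5S)-5-[(3S)-3-hydroxyhexa-1,5-dien-2-yl]-2-methylcyclohex-2-en-1-one
Product: 6 (5S)-5-[(3S)-3-(tert-butyldimethylsilyloxy)hexa-1,5-dien-2-yl]-2-methylcyclohex-2-en-1-one
Conditions: TBSCl, imidazole, DMF, rt
Reagents that add atoms: tert-butyldimethylsilyl chloride, CC(C)(C)[Si](C)(C)Cl
Why: Standard silylation of a secondary alcohol; the silyl ether keeps C8 inert to the enolate and palladium chemistry of steps 7 and 8 and prevents the hydroxyl from opening the later C10/C11 epoxide.

Step 5
Reactants: 6 (5S)-5-[(3S)-3-(tert-butyldimethylsilyloxy)hexa-1,5-dien-2-yl]-2-methylcyclohex-2-en-1-one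
Product: 7 (5S)-5-[(3S)-3-(tert-butyldimethylsilyloxy)-6-methylhepta-1,5-dien-2-yl]-2-methylcyclohex-2-en-1-one
Conditions: 2-methylbut-2-ene (excess), second-generation Grubbs catalyst RuCl2(=CHPh)(PCy3)(H2IMes) (cat.), CH2Cl2, 35 °C
Reagents that add atoms: 2-methylbut-2-ene, CC=C(C)C
Why: Olefin cross-metathesis of a monosubstituted alkene with excess 2-methylbut-2-ene installs the prenyl terminus; the hindered 1,1-disubstituted C7=C14 alkene and the trisubstituted enone do not engage the ruthenium carbene, and ring closure between the two chain alkenes would require a cyclobutene.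

Step 6
Reactants: 7 (5S)-5-[(3S)-3-(tert-butyldimethylsilyloxy)-6-methylhepta-1,5-dien-2-yl]-2-methylcyclohex-2-en-1-one
Product: 8 (5S)-5-{(3S)-3-(tert-butyldimethylsilyloxy)-4-[(2R)-3,3-dimethyloxiran-2-yl]but-1-en-2-yl}-2-methylcyclohex-2-en-1-one
Conditions: D-fructose-derived Shi ketone (cat.), KHSO5 (as 2KHSO5·KHSO4·K2SO4), K2CO3, Bu4NHSO4, Na2B4O7 buffer, MeCN/CH2(OMe)2/H2O, 0 °C
Reagents that add atoms: potassium peroxymonosulfate, [K+].[O-]S(=O)(=O)OO
Why: Shi epoxidation: the chiral dioxirane formed in situ transfers oxygen through a spiro transition state, and the D-fructose-derived ketone should give the (R)-epoxide at C10 from a 2-methylalk-2-ene. The trisubstituted prenyl alkene is the most electron-rich; the enone and the C7=C14 alkene next to the silyloxy carbon should react much more slowly.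

Step 7
Reactants: 8 (5S)-5-{(3S)-3-(tert-butyldimethylsilyloxy)-4-[(2R)-3,3-dimethyloxiran-2-yl]but-1-en-2-yl}-2-methylcyclohex-2-en-1-one
Product: 10 (6S)-6-{(3S)-3-(tert-butyldimethylsilyloxy)-4-[(2R)-3,3-dimethyloxiran-2-yl]but-1-en-2-yl}-3-methylcyclohexa-1,3-dien-2-yl trifluoromethanesulfonate, via lithium dienolate 9 (not isolated)
Conditions: LiN(iPr)2, THF, −78 °C; then PhNTf2, −78 to 0 °C
Reagents that add atoms: N-phenylbis(trifluoromethanesulfonimide), O=S(=O)(N(c1ccccc1)S(=O)(=O)C(F)(F)F)C(F)(F)F
Why: Kinetic α′-deprotonation of the enone at the ring CH2 next to the carbonyl (C2) gives the cross-conjugated dienolate, which is O-sulfonylated; this is the standard route from 2-methylcyclohex-2-enones to 2-triflyloxy-1,3-dienes. The epoxide and silyl ether are inert at −78 °C.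

Step 8
Reactants: 10 (6S)-6-{(3S)-3-(tert-butyldimethylsilyloxy)-4-[(2R)-3,3-dimethyloxiran-2-yl]but-1-en-2-yl}-3-methylcyclohexa-1,3-dien-2-yl trifluoromethanesulfonate
Product: 11 tert-butyl{[(2S)-1-[(2R)-3,3-dimethyloxiran-2-yl]-3-[(1S)-4-methylcyclohexa-2,4-dien-1-yl]but-3-en-2-yl]oxy}dimethylsilane
Conditions: Pd(OAc)2 (cat.), PPh3, HCO2H, Bu3N, DMF, 40 °C
Reagents that add atoms: none
Why: Palladium-catalysed formate reduction of an alkenyl triflate: oxidative addition of zerovalent palladium into the C–O bond, formate exchange, loss of CO2 and reductive elimination of C–H leave the C2=C3–C4=C5 diene in place. With C8 as a silyl ether no allylic leaving group is offered to the catalyst.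

Step 9
Reactants: 11 tert-butyl{[(2S)-1-[(2R)-3,3-dimethyloxiran-2-yl]-3-[(1S)-4-methylcyclohexa-2,4-dien-1-yl]but-3-en-2-yl]oxy}dimethylsilane
Product: 12 (2S)-1-[(2R)-3,3-dimethyloxiran-2-yl]-3-[(1S)-4-methylcyclohexa-2,4-dien-1-yl]but-3-en-2-ol
Conditions: Bu4NF, THF, 0 °C to rt
Reagents that add atoms: none
Why: Fluoride cleavage of the silyl ether; under these non-acidic conditions neither the diene nor the epoxide should be affected, and attack of the alkoxide on the epoxide would need a disfavoured four- or five-membered closure.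

Step 10
Reactants: 12 (2S)-1-[(2R)-3,3-dimethyloxiran-2-yl]-3-[(1S)-4-methylcyclohexa-2,4-dien-1-yl]but-3-en-2-ol; 13 tiglic acid, (2E)-2-methylbut-2-enoic acid
Product: 14 (2S)-1-[(2R)-3,3-dimethyloxiran-2-yl]-3-[(1S)-4-methylcyclohexa-2,4-dien-1-yl]but-3-en-2-yl (2E)-2-methylbut-2-enoate
Conditions: DCC, DMAP, CH2Cl2, 0 °C to rt
Reagents that add atoms: none
Why: Steglich esterification with retention at C8; the (E)-acid is the stable isomer and does not isomerise under DMAP catalysis, and the free acid avoids the ketene pathway that can deconjugate unsaturated acyl chlorides.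

Step 11
Reactants: 14 (2S)-1-[(2R)-3,3-dimethyloxiran-2-yl]-3-[(1S)-4-methylcyclohexa-2,4-dien-1-yl]but-3-en-2-yl (2E)-2-methylbut-2-enoate
Product: 16 (2S)-1-[(2R)-3,3-dimethyloxiran-2-yl]-3-[(1R,2S)-2-hydroxy-4-methyl-5-oxocyclohex-3-en-1-yl]but-3-en-2-yl (2E)-2-methylbut-2-enoate (C2 hydroxyl trans to the chain), via anti-endoperoxide 15 (not isolated)
Conditions: O2, tetraphenylporphyrin (cat.), visible light, CH2Cl2, −20 °C; then Et3N, 0 °C to rt
Reagents that add atoms: dioxygen, O=O
Why: Sensitised excitation gives singlet oxygen, which adds suprafacially across C2 and C5 of the s-cis-locked diene in a [4+2] cycloaddition to form the 2,3-dioxabicyclo[2.2.2]oct-5-ene 15. Triethylamine then removes the bridgehead C5–H with concerted O–O cleavage (Kornblum–DeLaMare rearrangement), so that C5 becomes the ketone, C2 keeps its oxygen as a hydroxyl and C3=C4 ends up conjugated. The closest known type is photooxygenation of 5-substituted 2-methylcyclohexa-1,3-dienes followed by amine-induced opening of the endoperoxide. The only ring closed is the transient six-membered 1,2-dioxine, formed by concerted cycloaddition and reopened in the same flask, so no new ring remains. The new stereocentre C2 is set by the face of oxygen approach, which the C1 stereocentre controls: the branched chain covers one face and oxygen should enter anti, leaving the C2 oxygen trans to the chain. Three selectivities are needed: anti facial addition, cycloaddition over ene reaction, and deprotonation at C5 over C2. The cisoid diene is by far the most electron-rich π system (the 1,1-disubstituted alkene and the tiglate are poor ene partners), C5–H is flanked by a CH2 group whereas C2–H lies beside the substituted C1, and a short exposure to the amine at low temperature limits onward isomerisation of the γ-hydroxy enone to the 1,4-diketone.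

Step 12
Reactants: 16 (2S)-1-[(2R)-3,3-dimethyloxiran-2-yl]-3-[(1R,2S)-2-hydroxy-4-methyl-5-oxocyclohex-3-en-1-yl]but-3-en-2-yl (2E)-2-methylbut-2-enoate
Product: 17 (2S)-3-[(1R,2S)-2-(tert-butyldimethylsilyloxy)-4-methyl-5-oxocyclohex-3-en-1-yl]-1-[(2R)-3,3-dimethyloxiran-2-yl]but-3-en-2-yl (2E)-2-methylbut-2-enoate
Conditions: TBSCl, imidazole, DMAP (cat.), DMF, rt
Reagents that add atoms: tert-butyldimethylsilyl chloride, CC(C)(C)[Si](C)(C)Cl
Why: Silylation under mildly basic, acid-free conditions avoids dehydration of the γ-hydroxy enone to a phenol; the bulky silyl ether protects C2–OH from oxidation in step 13 and becomes the directing group of step 14.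

Step 13
Reactants: 17 (2S)-3-[(1R,2S)-2-(tert-butyldimethylsilyloxy)-4-methyl-5-oxocyclohex-3-en-1-yl]-1-[(2R)-3,3-dimethyloxiran-2-yl]but-3-en-2-yl (2E)-2-methylbut-2-enoate
Product: 18 (2S)-3-[(1S,2S,6S)-6-acetoxy-2-(tert-butyldimethylsilyloxy)-4-methyl-5-oxocyclohex-3-en-1-yl]-1-[(2R)-3,3-dimethyloxiran-2-yl]but-3-en-2-yl (2E)-2-methylbut-2-enoate (acetate trans to the chain)
Conditions: Mn(OAc)3 (dried azeotropically), benzene, reflux
Reagents that add atoms: manganese triacetate, [Mn+3].CC(=O)[O-].CC(=O)[O-].CC(=O)[O-]
Why: α′-Acetoxylation of an enone by Mn(OAc)3 (trivalent manganese): the manganese enolate formed at C6 transfers acetate to that carbon. The acetate should enter anti to the adjacent C1 chain, and this trans, diequatorial arrangement is also the thermodynamic one, so any cis isomer can be equilibrated through the enol.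

Step 14
Reactants: 18 (2S)-3-[(1S,2S,6S)-6-acetoxy-2-(tert-butyldimethylsilyloxy)-4-methyl-5-oxocyclohex-3-en-1-yl]-1-[(2R)-3,3-dimethyloxiran-2-yl]but-3-en-2-yl (2E)-2-methylbut-2-enoate
Product: 19 (2S)-3-[(1S,2R,3S,4S,6S)-6-acetoxy-2-(tert-butyldimethylsilyloxy)-3,4-epoxy-4-methyl-5-oxocyclohexyl]-1-[(2R)-3,3-dimethyloxiran-2-yl]but-3-en-2-yl (2E)-2-methylbut-2-enoate (ring epoxide cis to the chain, trans to the silyloxy group)
Conditions: t-BuOOH (anhydrous), DBU, CH2Cl2, 0 °C to rt
Reagents that add atoms: tert-butyl hydroperoxide, CC(C)(C)OO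
Why: Weitz–Scheffer nucleophilic epoxidation: tert-butylperoxide adds to C3 and the enolate closes on the O–O bond. Attack anti to the adjacent bulky C2 silyloxy group (antiperiplanar to its C–O bond) should put the epoxide on the chain face and set C3 and C4 together; the non-nucleophilic amine base spares the acetate, and the tiglates are too poor as acceptors to react.

Step 15
Reactants: 19 (2S)-3-[(1S,2R,3S,4S,6S)-6-acetoxy-2-(tert-butyldimethylsilyloxy)-3,4-epoxy-4-methyl-5-oxocyclohexyl]-1-[(2R)-3,3-dimethyloxiran-2-yl]but-3-en-2-yl (2E)-2-methylbut-2-enoate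
Product: 20 (2S)-3-[(1R,2R,3S,4S,6S)-6-acetoxy-3,4-epoxy-2-hydroxy-4-methyl-5-oxocyclohexyl]-1-[(2R)-3,3-dimethyloxiran-2-yl]but-3-en-2-yl (2E)-2-methylbut-2-enoate (C2 hydroxyl trans to chain and epoxide)
Conditions: HF·pyridine, pyridine, THF, 0 °C to rt
Reagents that add atoms: none
Why: Buffered fluoride desilylation; the mildly acidic medium avoids alkoxide formation and so prevents both Payne rearrangement of the trans epoxy alcohol and acetate loss, while excess pyridine protects the epoxides.

Step 16
Reactants: 20 (2S)-3-[(1R,2R,3S,4S,6S)-6-acetoxy-3,4-epoxy-2-hydroxy-4-methyl-5-oxocyclohexyl]-1-[(2R)-3,3-dimethyloxiran-2-yl]but-3-en-2-yl (2E)-2-methylbut-2-enoate; 13 tiglic acid, (2E)-2-methylbut-2-enoic acid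
Product: 21 the target, (2S)-3-{(1R,2S,3S,4S,6S)-6-acetoxy-3,4-epoxy-4-methyl-2-[(2E)-2-methylbut-2-enoyloxy]-5-oxocyclohexyl}-1-[(2R)-3,3-dimethyloxiran-2-yl]but-3-en-2-yl (2E)-2-methylbut-2-enoate
Conditions: PPh3, DIAD, toluene, 0 °C to rt
Reagents that add atoms: none
Why: Mitsunobu esterification: the C2 hydroxyl is activated as its alkoxyphosphonium ion and displaced by tiglate in an SN2 step, which inverts C2 and places the ester cis to the chain and the epoxide. The neutral conditions leave the epoxy ketone and acetate untouched.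

## Compound list

1 | (S)-(+)-carvone, (5S)-2-methyl-5-(prop-1-en-2-yl)cyclohex-2-en-1-one | C=C(C)[C@@H]1CC(=O)C(C)=CC1 | starting material
2 | (5S)-5-(3-chloroprop-1-en-2-yl)-2-methylcyclohex-2-en-1-one | C=C(CCl)[C@@H]1CC(=O)C(C)=CC1 | intermediate
3 | 2-[(1S)-4-methyl-5-oxocyclohex-3-en-1-yl]prop-2-enal | C=C(C=O)[C@@H]1CC(=O)C(C)=CC1 | intermediate
4 | (3S)-2-[(1S)-4-methyl-5-oxocyclohex-3-en-1-yl]hexa-1,5-dien-3-yl diisopinocampheylborinate (isopinocampheyl groups from (+)-α-pinene; forms in the flask, not isolated) | C=C([C@@H]1CC(=O)C(C)=CC1)[C@H](CC=C)OB([C@@H]1C[C@@H]2C[C@H]([C@H]1C)C2(C)C)[C@@H]1C[C@@H]2C[C@H]([C@H]1C)C2(C)C | intermediate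
5 | (5S)-5-[(3S)-3-hydroxyhexa-1,5-dien-2-yl]-2-methylcyclohex-2-en-1-one | C=C([C@@H]1CC(=O)C(C)=CC1)[C@H](CC=C)O | intermediate
6 | (5S)-5-[(3S)-3-(tert-butyldimethylsilyloxy)hexa-1,5-dien-2-yl]-2-methylcyclohex-2-en-1-one | C=C([C@@H]1CC(=O)C(C)=CC1)[C@H](CC=C)O[Si](C)(C)C(C)(C)C | intermediate
7 | (5S)-5-[(3S)-3-(tert-butyldimethylsilyloxy)-6-methylhepta-1,5-dien-2-yl]-2-methylcyclohex-2-en-1-one | C=C([C@@H]1CC(=O)C(C)=CC1)[C@H](CC=C(C)C)O[Si](C)(C)C(C)(C)C | intermediate
8 | (5S)-5-{(3S)-3-(tert-butyldimethylsilyloxy)-4-[(2R)-3,3-dimethyloxiran-2-yl]but-1-en-2-yl}-2-methylcyclohex-2-en-1-one | C=C([C@@H]1CC(=O)C(C)=CC1)[C@H](C[C@H]1OC1(C)C)O[Si](C)(C)C(C)(C)C | intermediate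
9 | lithium (6S)-6-{(3S)-3-(tert-butyldimethylsilyloxy)-4-[(2R)-3,3-dimethyloxiran-2-yl]but-1-en-2-yl}-3-methylcyclohexa-1,3-dien-2-olate (forms in the flask, not isolated) | C=C([C@@H]1C=C([O-])C(C)=CC1)[C@H](C[C@H]1OC1(C)C)O[Si](C)(C)C(C)(C)C.[Li+] | intermediate
10 | (6S)-6-{(3S)-3-(tert-butyldimethylsilyloxy)-4-[(2R)-3,3-dimethyloxiran-2-yl]but-1-en-2-yl}-3-methylcyclohexa-1,3-dien-2-yl trifluoromethanesulfonate | C=C([C@@H]1C=C(OS(=O)(=O)C(F)(F)F)C(C)=CC1)[C@H](C[C@H]1OC1(C)C)O[Si](C)(C)C(C)(C)C | intermediate
11 | tert-butyl{[(2S)-1-[(2R)-3,3-dimethyloxiran-2-yl]-3-[(1S)-4-methylcyclohexa-2,4-dien-1-yl]but-3-en-2-yl]oxy}dimethylsilane | C=C([C@@H]1C=CC(C)=CC1)[C@H](C[C@H]1OC1(C)C)O[Si](C)(C)C(C)(C)C | intermediate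
12 | (2S)-1-[(2R)-3,3-dimethyloxiran-2-yl]-3-[(1S)-4-methylcyclohexa-2,4-dien-1-yl]but-3-en-2-ol | C=C([C@@H]1C=CC(C)=CC1)[C@H](C[C@H]1OC1(C)C)O | intermediate
13 | tiglic acid, (2E)-2-methylbut-2-enoic acid | C/C=C(\C)C(=O)O | starting material
14 | (2S)-1-[(2R)-3,3-dimethyloxiran-2-yl]-3-[(1S)-4-methylcyclohexa-2,4-dien-1-yl]but-3-en-2-yl (2E)-2-methylbut-2-enoate | C=C([C@@H]1C=CC(C)=CC1)[C@H](C[C@H]1OC1(C)C)OC(=O)/C(C)=C/C | intermediate
15 | endoperoxide of 14: 2,3-dioxabicyclo[2.2.2]oct-5-ene with the O–O bridge joining C2 and C5 on the face anti to the chain (C1 R, C2 S, C5 S; forms in the flask, not isolated) | C=C([C@@H]1[C@@H]2C=C(C)[C@H](C1)OO2)[C@H](C[C@H]1OC1(C)C)OC(=O)/C(C)=C/C | intermediate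
16 | (2S)-1-[(2R)-3,3-dimethyloxiran-2-yl]-3-[(1R,2S)-2-hydroxy-4-methyl-5-oxocyclohex-3-en-1-yl]but-3-en-2-yl (2E)-2-methylbut-2-enoate | C=C([C@@H]1[C@@H](O)C=C(C)C(=O)C1)[C@H](C[C@H]1OC1(C)C)OC(=O)/C(C)=C/C | intermediate
17 | (2S)-3-[(1R,2S)-2-(tert-butyldimethylsilyloxy)-4-methyl-5-oxocyclohex-3-en-1-yl]-1-[(2R)-3,3-dimethyloxiran-2-yl]but-3-en-2-yl (2E)-2-methylbut-2-enoate | C=C([C@@H]1[C@@H](O[Si](C)(C)C(C)(C)C)C=C(C)C(=O)C1)[C@H](C[C@H]1OC1(C)C)OC(=O)/C(C)=C/C | intermediate
18 | (2S)-3-[(1S,2S,6S)-6-acetoxy-2-(tert-butyldimethylsilyloxy)-4-methyl-5-oxocyclohex-3-en-1-yl]-1-[(2R)-3,3-dimethyloxiran-2-yl]but-3-en-2-yl (2E)-2-methylbut-2-enoate | C=C([C@@H]1[C@@H](O[Si](C)(C)C(C)(C)C)C=C(C)C(=O)[C@H]1OC(C)=O)[C@H](C[C@H]1OC1(C)C)OC(=O)/C(C)=C/C | intermediate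
19 | (2S)-3-[(1S,2R,3S,4S,6S)-6-acetoxy-2-(tert-butyldimethylsilyloxy)-3,4-epoxy-4-methyl-5-oxocyclohexyl]-1-[(2R)-3,3-dimethyloxiran-2-yl]but-3-en-2-yl (2E)-2-methylbut-2-enoate | C=C([C@@H]1[C@@H](O[Si](C)(C)C(C)(C)C)[C@@H]2O[C@]2(C)C(=O)[C@H]1OC(C)=O)[C@H](C[C@H]1OC1(C)C)OC(=O)/C(C)=C/C | intermediate
20 | (2S)-3-[(1R,2R,3S,4S,6S)-6-acetoxy-3,4-epoxy-2-hydroxy-4-methyl-5-oxocyclohexyl]-1-[(2R)-3,3-dimethyloxiran-2-yl]but-3-en-2-yl (2E)-2-methylbut-2-enoate | C=C([C@@H]1[C@@H](O)[C@@H]2O[C@]2(C)C(=O)[C@H]1OC(C)=O)[C@H](C[C@H]1OC1(C)C)OC(=O)/C(C)=C/C | intermediate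
21 | (2S)-3-{(1R,2S,3S,4S,6S)-6-acetoxy-3,4-epoxy-4-methyl-2-[(2E)-2-methylbut-2-enoyloxy]-5-oxocyclohexyl}-1-[(2R)-3,3-dimethyloxiran-2-yl]but-3-en-2-yl (2E)-2-methylbut-2-enoate | C=C([C@@H]1[C@H](OC(=O)/C(C)=C/C)[C@@H]2O[C@]2(C)C(=O)[C@H]1OC(C)=O)[C@H](C[C@H]1OC1(C)C)OC(=O)/C(C)=C/C | target

## Step count and least certain steps

Total: 16 steps. Longest linear sequence: 16 steps from 1 (13 is used as purchased).

**Step 11 (key step).**
- What may go wrong: face discrimination may be incomplete, because singlet oxygen is a small reagent with an early transition state and the C1 substituent is its only guide. The amine may also remove the C2 bridgehead proton in part, or carry the γ-hydroxy enone on to the 1,4-diketone.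
- Fallback, from 14 back to 16: run the photooxygenation without amine and isolate endoperoxide 15 by chromatography at low temperature, separating any syn adduct. Reduce the O–O bond with thiourea in methanol to the cis-enediol, (2S)-1-[(2R)-3,3-dimethyloxiran-2-yl]-3-[(1R,2S,5S)-2,5-dihydroxy-4-methylcyclohex-3-en-1-yl]but-3-en-2-yl (2E)-2-methylbut-2-enoate F1. Then oxidise only the more accessible C5 allylic alcohol (flanked by CH2) with MnO2 in CH2Cl2 to return to 16. The base-induced step, and with it the site-of-deprotonation question, is replaced by reduction and selective oxidation.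

**Step 14.**
- What may go wrong: the C1 chain by itself favours conjugate attack trans to it, which opposes the silyloxy group, so facial selectivity may be eroded. The basic peroxide may also remove or shift the C6 acetate.
- Fallback, from 18 back to 19: reduce the ketone with NaBH4/CeCl3·7H2O in MeOH at −78 °C (Luche reduction). Axial hydride delivery to the all-equatorial conformer should place the C5 hydroxyl on the chain face, giving the allylic alcohol, the C5 carbinol of 18 with hydroxyl cis to the chain F2. Epoxidise under hydroxyl direction with VO(acac)2/t-BuOOH to the epoxy alcohol, the C5 carbinol of 19 F3. Oxidise with Dess–Martin periodinane to 19. The epoxide face is then set by a directing hydroxyl and an electrophilic oxidant.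

**Step 16.**
- What may go wrong: the displacement has to occur on the face that carries both the chain and the epoxide. With the weakly acidic tiglic acid, acyl transfer with retention or elimination may outrun SN2 substitution.
- Fallback, from 20 back to 21: perform the Mitsunobu reaction with chloroacetic acid, which is known to invert hindered alcohols, to give the inverted chloroacetate, the C2 chloroacetate of 21 in place of its C2 tiglate F4. Remove the chloroacetyl group selectively with thiourea/NaHCO3 in ethanol to the cis epoxy alcohol, the C2 epimer of 20 F5. Esterify with 13 (DCC, DMAP) to reach 21.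

**Step 13.**
- What may go wrong: the acetic acid released in hot benzene and the Lewis-acidic manganese salts may open the 2,2-dimethyloxirane or loosen the silyl ether, and the trans selectivity may be incomplete.
- Fallback, from 17 back to 18: form the cross-conjugated silyl dienol ether with LiN(SiMe3)2/Me3SiCl at −78 °C, the 5-trimethylsilyloxy-3,5-diene of 17 F6. Oxidise it with dimethyldioxirane at −78 °C (Rubottom oxidation, oxygen entering anti to the chain) to the α′-hydroxy enone, the C6 alcohol corresponding to 18 F7. Acetylate with Ac2O/pyridine to 18.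

**Step 2.**
- What may go wrong: displacement of the allylic chloride by the N-oxide may be slow, and the 2-substituted acrolein may oligomerise during a long reaction.
- Fallback, from 2 back to 3: displace chloride with KOAc (Bu4NI, DMF) to the allylic acetate, [2-[(1S)-4-methyl-5-oxocyclohex-3-en-1-yl]prop-2-en-1-yl] acetate F8. Methanolyse with K2CO3/MeOH to the allylic alcohol, (5S)-5-(3-hydroxyprop-1-en-2-yl)-2-methylcyclohex-2-en-1-one F9. Oxidise with MnO2 to 3.

## Further compounds

F1 | step 11 | (2S)-1-[(2R)-3,3-dimethyloxiran-2-yl]-3-[(1R,2S,5S)-2,5-dihydroxy-4-methylcyclohex-3-en-1-yl]but-3-en-2-yl (2E)-2-methylbut-2-enoate (both hydroxyls trans to the chain) | C=C([C@@H]1[C@@H](O)C=C(C)[C@@H](O)C1)[C@H](C[C@H]1OC1(C)C)OC(=O)/C(C)=C/C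
F2 | step 14 | C5 allylic alcohol from 18 (C5 hydroxyl cis to the chain, trans to the C6 acetate) | C=C([C@@H]1[C@@H](O[Si](C)(C)C(C)(C)C)C=C(C)[C@H](O)[C@H]1OC(C)=O)[C@H](C[C@H]1OC1(C)C)OC(=O)/C(C)=C/C
F3 | step 14 | C5 carbinol of 19 (3,4-epoxide and C5 hydroxyl both cis to the chain) | C=C([C@@H]1[C@@H](O[Si](C)(C)C(C)(C)C)[C@@H]2O[C@]2(C)[C@H](O)[C@H]1OC(C)=O)[C@H](C[C@H]1OC1(C)C)OC(=O)/C(C)=C/C
F4 | step 16 | C2 chloroacetate analogue of 21 (chloroacetoxy group cis to chain and epoxide) | C=C([C@@H]1[C@H](OC(=O)CCl)[C@@H]2O[C@]2(C)C(=O)[C@H]1OC(C)=O)[C@H](C[C@H]1OC1(C)C)OC(=O)/C(C)=C/C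
F5 | step 16 | C2 epimer of 20 (C2 hydroxyl cis to chain and epoxide) | C=C([C@@H]1[C@H](O)[C@@H]2O[C@]2(C)C(=O)[C@H]1OC(C)=O)[C@H](C[C@H]1OC1(C)C)OC(=O)/C(C)=C/C
F6 | step 13 | trimethylsilyl dienol ether of 17 (C5–OSiMe3, C5=C6 and C3=C4) | C=C([C@@H]1[C@@H](O[Si](C)(C)C(C)(C)C)C=C(C)C(O[Si](C)(C)C)=C1)[C@H](C[C@H]1OC1(C)C)OC(=O)/C(C)=C/C
F7 | step 13 | C6 alcohol corresponding to 18 (C6 hydroxyl trans to the chain) | C=C([C@@H]1[C@@H](O[Si](C)(C)C(C)(C)C)C=C(C)C(=O)[C@H]1O)[C@H](C[C@H]1OC1(C)C)OC(=O)/C(C)=C/C
F8 | step 2 | [2-[(1S)-4-methyl-5-oxocyclohex-3-en-1-yl]prop-2-en-1-yl] acetate | C=C(COC(C)=O)[C@@H]1CC(=O)C(C)=CC1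
F9 | step 2 | (5S)-5-(3-hydroxyprop-1-en-2-yl)-2-methylcyclohex-2-en-1-one | C=C(CO)[C@@H]1CC(=O)C(C)=CC1
A1 | alternative 1 | (1E,3E)-1,4-bis(tert-butyldimethylsilyloxy)-2-methylbuta-1,3-diene | CC(=C\O[Si](C)(C)C(C)(C)C)/C=C/O[Si](C)(C)C(C)(C)C
A2 | alternative 1 | (E)-4-acetoxybut-3-en-2-one | CC(=O)/C=C/OC(C)=O
A3 | alternative 1 | 1-acetyl-2,5-bis(tert-butyldimethylsilyloxy)-4-methylcyclohex-3-en-6-yl acetate (acetate trans to the acetyl group) | CC(=O)[C@@H]1[C@H](O[Si](C)(C)C(C)(C)C)C=C(C)[C@H](O[Si](C)(C)C(C)(C)C)[C@H]1OC(C)=O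
A4 | alternative 2 | open-chain keto aldehyde: C5 aldehyde and C4 methyl ketone, C6 4-methoxybenzyl ether, C3 triethylsilyl ether, C2 and C8 tert-butyldimethylsilyl ethers, C10/C11 epoxide | C=C([C@H]([C@H](O[Si](C)(C)C(C)(C)C)[C@@H](O[Si](CC)(CC)CC)C(C)=O)[C@H](OCc1ccc(OC)cc1)C=O)[C@H](C[C@H]1OC1(C)C)O[Si](C)(C)C(C)(C)C
A5 | alternative 2 | cyclic tertiary α-hydroxy ketone with the C4 carbinol trans to the C3 silyloxy group | C=C([C@@H]1[C@H](O[Si](C)(C)C(C)(C)C)[C@@H](O[Si](CC)(CC)CC)[C@](C)(O)C(=O)[C@H]1OCc1ccc(OC)cc1)[C@H](C[C@H]1OC1(C)C)O[Si](C)(C)C(C)(C)C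
A6 | alternative 3 | manno-configured methyl 4-O-acetyl-3,6-dideoxy-2-O-(4-methoxybenzyl)-3-C-[(3S)-3-(tert-butyldimethylsilyloxy)-6-methylhepta-1,5-dien-2-yl]hex-5-enopyranoside (one anomer drawn; the anomeric centre is lost in the reaction) | C=C([C@@H]1[C@H](OCc2ccc(OC)cc2)[C@@H](OC)OC(=C)[C@H]1OC(C)=O)[C@H](CC=C(C)C)O[Si](C)(C)C(C)(C)C
A7 | alternative 3 | 6-acetoxy-3-hydroxy-2-(4-methoxybenzyloxy)-1-alkenylcyclohexan-5-one | C=C([C@@H]1[C@H](OCc2ccc(OC)cc2)[C@@H](O)CC(=O)[C@H]1OC(C)=O)[C@H](CC=C(C)C)O[Si](C)(C)C(C)(C)C
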